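**Plan**

Labels: flavan unit O1, C2, C3, C4, C4a, C5–C8, C8a with rings A, B, C; chalcan chain Ca (diarylmethine on C6), Cb (carbinol), Cc (CH2); ring D (phloroglucinol) on Cc, ring E (pyrogallol) on Ca.
Retrosynthetic cuts, in order: the two gallate esters; C2–C3 of ring C; the O1–CH2 bond that brings in ring B and C2; C4a–C4 (Claisen shift of an O1 allyl group, later cut to the C3 aldehyde); Cc–ring D (aryllithium on a terminal epoxide); Ca–ring E and Cb–O (conjugate addition and enolate hydroxylation on an enoyl imide whose β-carbon is the formyl carbon of 2,4,6-trihydroxybenzaldehyde).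
Feature used: C2 is benzylic and bound to the aryl ether oxygen O1, and ring A holds it ortho to the C4 chain, 1,7 to the oxygen of a C3 aldehyde; ring B and C2 can therefore enter as an ordinary benzyl ether, and ring C can be closed between two oxygen-bearing carbons by intramolecular hydrogen transfer and radical recombination.
Forward order: ring A aldehyde → chain Ca–Cb–Cc with rings E and D → Claisen shift to C4a (O5 and O7 carry the same silyl group, so C4a and C8 are equivalent and the 6-linkage is fixed by symmetry) → ring B ether → ring C by photocyclisation → oxidation and asymmetric reduction → both gallates → deprotection.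
Stereochemistry: Ca and Cb from the (S)-4-benzyloxazolidinone auxiliary (steps 4 and 5); C2 and C3 from a dynamic kinetic asymmetric transfer hydrogenation of the flavan-3-one (step 15), so the photochemical step needs no stereocontrol.

Key step: step 13

Shorthand: TBS = tert-butyldimethylsilyl; Bn = benzyl; Ar345 = 3,4,5-tris(benzyloxy)phenyl; Ar246 = 2,4,6-tris(benzyloxy)phenyl; ArA = 4-(allyloxy)-2,6-bis(TBS-oxy)phenyl.
Assumption: compounds 4, 6, 13, 18 and 25 are taken as purchasable; 6 is otherwise one benzylation away from 5-bromobenzene-1,2,3-triol.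

**Route**

Step 1
Reactants: 1 2,4,6-trihydroxybenzaldehyde
Product: 2 4-(allyloxy)-2,6-dihydroxybenzaldehyde
Conditions: allyl bromide (1.0 equiv), K2CO3 (1.0 equiv), DMF, 0 °C to rt
Reagents that add atoms: allyl bromide, C=CCBr
Why: Williamson etherification in which the 4-OH, the most acidic hydroxyl and the only one not hydrogen-bonded to the formyl group, should react first with one equivalent of halide.

Step 2
Reactants: 2 4-(allyloxy)-2,6-dihydroxybenzaldehyde
Product: 3 4-(allyloxy)-2,6-bis(TBS-oxy)benzaldehyde (ArA–CHO)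
Conditions: TBSCl (2.5 equiv), imidazole, DMF, rt
Reagents that add atoms: tert-butyldimethylsilyl chloride, CC(C)(C)[Si](C)(C)Cl
Why: Imidazole-promoted silylation of both equivalent ortho phenols; silyl ethers are chosen because they offer no abstractable α-hydrogen in step 13.

Step 3
Reactants: 3 ArA–CHO; 4 (S)-4-benzyl-3-[(diethoxyphosphoryl)acetyl]oxazolidin-2-one
Product: 5 (S)-4-benzyl-3-[(E)-3-ArA-acryloyl]oxazolidin-2-one
Conditions: NaH, THF, 0 °C to rt
Reagents that add atoms: none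
Why: Horner–Wadsworth–Emmons olefination with a stabilised phosphonate should give the (E)-enoyl imide.

Step 4
Reactants: 5 (S)-4-benzyl-3-[(E)-3-ArA-acryloyl]oxazolidin-2-one; 6 5-bromo-1,2,3-tris(benzyloxy)benzene
Product: 8 (S)-4-benzyl-3-[(3R)-3-ArA-3-Ar345-propanoyl]oxazolidin-2-one, via [3,4,5-tris(benzyloxy)phenyl]magnesium bromide 7 (not isolated)
Conditions: 6, Mg, THF, 50 °C; then CuBr·SMe2, THF/Me2S, −40 °C; then 5, −40 to −10 °C; aqueous quench
Reagents that add atoms: none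
Why: Auxiliary-controlled conjugate addition of an arylcopper reagent to the magnesium-chelated s-cis N-enoyl oxazolidinone, in which the aryl group should add to the β-carbon face opposite the C4 benzyl group and so set Ca.

Step 5
Reactants: 8 (S)-4-benzyl-3-[(3R)-3-ArA-3-Ar345-propanoyl]oxazolidin-2-one
Product: 9 (S)-4-benzyl-3-[(2S,3R)-2-hydroxy-3-ArA-3-Ar345-propanoyl]oxazolidin-2-one
Conditions: NaN(SiMe3)2, THF, −78 °C; then 2-(benzenesulfonyl)-3-phenyloxaziridine; AcOH quench at −78 °C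
Reagents that add atoms: 2-(benzenesulfonyl)-3-phenyloxaziridine (Davis oxaziridine), O=S(=O)(c1ccccc1)N1OC1c1ccccc1
Why: Evans enolate hydroxylation, in which the chelated Z sodium enolate should be oxidised on the face opposite the auxiliary benzyl group and so set Cb.

Step 6
Reactants: 9 (S)-4-benzyl-3-[(2S,3R)-2-hydroxy-3-ArA-3-Ar345-propanoyl]oxazolidin-2-one
Product: 10 (2S,3R)-3-ArA-3-Ar345-propane-1,2-diol
Conditions: LiBH4, MeOH (1 equiv), THF, 0 °C
Reagents that add atoms: none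
Why: Reductive removal of the auxiliary by hydride attack at the exocyclic imide carbonyl, which leaves Ca and Cb untouched.

Step 7
Reactants: 10 (2S,3R)-3-ArA-3-Ar345-propane-1,2-diol
Product: 12 (S)-2-[(R)-ArA(Ar345)methyl]oxirane, via primary 4-toluenesulfonate 11 (not isolated)
Conditions: TsCl, Et3N, Bu2SnO (cat.), CH2Cl2, 0 °C to rt; then DBU, rt
Reagents that add atoms: none
Why: Tin-acetal-catalysed selective sulfonylation of the primary hydroxyl followed by intramolecular Williamson closure should give the terminal epoxide without bond changes at Cb.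

Step 8
Reactants: 12 (S)-2-[(R)-ArA(Ar345)methyl]oxirane; 13 1,3,5-tris(benzyloxy)benzene
Product: 15 (1R,2R)-1-ArA-1-Ar345-3-Ar246-propan-2-ol, via [2,4,6-tris(benzyloxy)phenyl]lithium 14 (not isolated)
Conditions: 13, n-BuLi, THF, 0 °C; then −78 °C, 12, BF3·OEt2; aqueous work-up
Reagents that add atoms: none
Why: Directed ortho-lithiation between two alkoxy groups and BF3-assisted SN2 opening of the epoxide at its CH2 carbon should attach ring D and free the Cb hydroxyl with its configuration unchanged.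

Step 9
Reactants: 15 (1R,2R)-1-ArA-1-Ar345-3-Ar246-propan-2-ol
Product: 16 (1R,2R)-1-ArA-1-Ar345-3-Ar246-propan-2-yl acetate
Conditions: Ac2O, DMAP, pyridine, rt
Reagents that add atoms: acetic anhydride, CC(=O)OC(C)=O
Why: DMAP-catalysed acetylation protects Cb–OH against the oxidation of step 14 with a group that does not absorb in the window used for step 13.

Step 10
Reactants: 16 (1R,2R)-1-ArA-1-Ar345-3-Ar246-propan-2-yl acetate
Product: 17 (1R,2R)-1-[3-allyl-4-hydroxy-2,6-bis(TBS-oxy)phenyl]-1-Ar345-3-Ar246-propan-2-yl acetate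
Conditions: N,N-diethylaniline, 190 °C, sealed tube
Reagents that add atoms: none
Why: Aromatic Claisen rearrangement of the O1 allyl ether, whose two ortho positions are equivalent because O5 and O7 carry the same group, should give one C-allyl phenol.

Step 11
Reactants: 17 the C-allyl phenol; 18 [3,4,5-tris(benzyloxy)phenyl]methanol
Product: 19 (1R,2R)-1-{3-allyl-2,6-bis(TBS-oxy)-4-[3,4,5-tris(benzyloxy)benzyloxy]phenyl}-1-Ar345-3-Ar246-propan-2-yl acetate
Conditions: PPh3, DIAD, THF, 0 °C to rt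
Reagents that add atoms: none
Why: Mitsunobu etherification of the phenol with a primary benzylic alcohol should place ring B and the future C2 on O1 under neutral conditions that spare the aryl silyl ethers.

Step 12
Reactants: 19 the O1 benzyl ether
Product: 20 (1R,2R)-1-{3-(2-oxoethyl)-2,6-bis(TBS-oxy)-4-[3,4,5-tris(benzyloxy)benzyloxy]phenyl}-1-Ar345-3-Ar246-propan-2-yl acetate
Conditions: OsO4 (2 mol%), NaIO4, 2,6-lutidine, dioxane/H2O (3:1), rt; used crude
Reagents that add atoms: sodium periodate, [Na+].[O-]I(=O)(=O)=O (terminal oxidant; its oxygen reaches C3 through OsO4)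
Why: Lemieux–Johnson dihydroxylation–cleavage of the terminal alkene should give the arylacetaldehyde without ozone, which would attack the electron-rich rings.

Step 13
Reactants: 20 the arylacetaldehyde
Product: 21 (1R,2R)-1-{3-hydroxy-5,7-bis(TBS-oxy)-2-Ar345-chroman-6-yl}-1-Ar345-3-Ar246-propan-2-yl acetate (mixture of C2/C3 isomers)
Conditions: hν (medium-pressure Hg lamp, Pyrex filter, λ > 300 nm), degassed benzene (0.005 M), rt
Reagents that add atoms: none
Why: Proposed new method: n→π* excitation of the aldehyde gives an oxygen-centred excited state that abstracts one of the two benzylic hydrogens on the O1–CH2 carbon (1,7-hydrogen transfer through an eight-membered transition state), and the 1,6-biradical so formed (hydroxy-substituted C3 radical and α-aryloxybenzyl C2 radical, two oxygen-bearing carbons of like polarity) recombines to the C2–C3 bond. The closest known reaction type is the Norrish–Yang photocyclisation of o-(benzyloxy)aryl ketones and aldehydes to 2-aryl-2,3-dihydrobenzofuran-3-ols by δ-hydrogen abstraction, together with Yang cyclisation through ε-hydrogen abstraction where γ-hydrogens are absent; new here is the homologated, non-conjugated arylacetaldehyde chromophore. Ring C closes as a six-membered ring by 1,6-recombination of the biradical termini C2 and C3. C2 and C3 form without useful control (a chair-like closure should favour the 2,3-trans isomers), which is accepted because step 14 removes C3 and makes C2 epimerisable and step 15 sets both. The step needs site selectivity in hydrogen abstraction and a preference for abstraction over α-cleavage with decarbonylation and over charge-transfer quenching by electron-rich ring A. The substrate secures the first because the O1–CH2–aryl hydrogens are the only weak C–H bonds within reach (C4a and C8a carry no hydrogen, O5 and O7 are silylated, the acetate and all other benzyl ethers sit on remote rings), and helps the second because no γ-hydrogen fragmentation path exists and, with no gallate yet present, only the aldehyde absorbs above 300 nm.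

Step 14
Reactants: 21 the chroman-3-ol mixture
Product: 22 (1R,2R)-1-{3-oxo-5,7-bis(TBS-oxy)-2-Ar345-chroman-6-yl}-1-Ar345-3-Ar246-propan-2-yl acetate (C2 epimers)
Conditions: Dess–Martin periodinane, CH2Cl2, 0 °C to rt
Reagents that add atoms: none
Why: Dess–Martin oxidation should converge all C2/C3 isomers on one flavan-3-one whose C2 is α to the ketone and therefore epimerisable.

Step 15
Reactants: 22 the flavan-3-one
Product: 23 (1R,2R)-1-{(2R,3R)-3-hydroxy-5,7-bis(TBS-oxy)-2-Ar345-chroman-6-yl}-1-Ar345-3-Ar246-propan-2-yl acetate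
Conditions: RuCl[(R,R)-TsDPEN](p-cymene) (5 mol%), HCO2H/Et3N (5:2), CH2Cl2, 30 °C
Reagents that add atoms: none
Why: Noyori–Ikariya asymmetric transfer hydrogenation under dynamic kinetic resolution, in which C2 equilibrates through the enol in the amine/formic acid medium and the (R,R)-catalyst is expected to reduce the (2R)-epimer by hydride delivery to the Si face of C3 anti to the C2 aryl group, giving the 2,3-cis (2R,3R) alcohol; the sense is assigned by analogy with aryl ketones and should be checked against the antipodal catalyst.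

Step 16
Reactants: 23 the (2R,3R)-flavan-3-ol acetate
Product: 24 (1R,2R)-1-{(2R,3R)-3-hydroxy-5,7-bis(TBS-oxy)-2-Ar345-chroman-6-yl}-1-Ar345-3-Ar246-propan-2-ol
Conditions: i-Bu2AlH (3.5 equiv), CH2Cl2, −78 °C; aqueous potassium sodium tartrate
Reagents that add atoms: none
Why: Reductive cleavage of the only ester present should free Cb–OH while aryl silyl ethers and benzyl ethers are inert to the hydride.

Step 17
Reactants: 24 the diol; 25 3,4,5-tris(benzyloxy)benzoic acid
Product: 26 the 3-O- and Cb-O-bis[3,4,5-tris(benzyloxy)benzoate] of 24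
Conditions: 25 (4 equiv), DCC, DMAP, CH2Cl2, rt to 40 °C
Reagents that add atoms: none
Why: Steglich esterification should acylate both secondary alcohols in one operation, the two phenols of ring A being still silylated.

Step 18
Reactants: 26 the bis-gallate
Product: 27 the 5,7-dihydroxy bis-gallate (26 without both TBS groups)
Conditions: Bu4NF, AcOH, THF, 0 °C
Reagents that add atoms: none
Why: Fluoride cleavage of the two aryl silyl ethers, buffered with acetic acid so that the gallate esters neither cleave nor migrate.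

Step 19
Reactants: 27 the pentadeca-O-benzyl ether
Product: 28 CNP0240551.1 (target)
Conditions: H2 (1 atm), Pd(OH)2/C, THF/MeOH (1:1), rt
Reagents that add atoms: none
Why: Neutral hydrogenolysis of the fifteen benzyl ethers, the standard last step for galloylated flavan-3-ols, should leave the esters, the cyclic C2–O1 bond and all four stereocentres intact.

**Compound list**

1 | 2,4,6-trihydroxybenzaldehyde | O=Cc1c(O)cc(O)cc1O | starting material
2 | 4-(allyloxy)-2,6-dihydroxybenzaldehyde | O=Cc1c(O)cc(OCC=C)cc1O | intermediate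
3 | 4-(allyloxy)-2,6-bis(TBS-oxy)benzaldehyde | O=Cc1c(O[Si](C)(C)C(C)(C)C)cc(OCC=C)cc1O[Si](C)(C)C(C)(C)C | intermediate
4 | (S)-4-benzyl-3-[(diethoxyphosphoryl)acetyl]oxazolidin-2-one | CCOP(=O)(OCC)CC(=O)N1[C@@H](Cc2ccccc2)COC1=O | starting material
5 | (S)-4-benzyl-3-[(E)-3-ArA-acryloyl]oxazolidin-2-one | O=C(/C=C/c1c(O[Si](C)(C)C(C)(C)C)cc(OCC=C)cc1O[Si](C)(C)C(C)(C)C)N1[C@@H](Cc2ccccc2)COC1=O | intermediate
6 | 5-bromo-1,2,3-tris(benzyloxy)benzene | Brc1cc(OCc2ccccc2)c(OCc2ccccc2)c(OCc2ccccc2)c1 | starting material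
7 | [3,4,5-tris(benzyloxy)phenyl]magnesium bromide | Br[Mg]c1cc(OCc2ccccc2)c(OCc2ccccc2)c(OCc2ccccc2)c1 | intermediate
8 | (S)-4-benzyl-3-[(3R)-3-ArA-3-Ar345-propanoyl]oxazolidin-2-one | O=C(C[C@H](c3cc(OCc4ccccc4)c(OCc4ccccc4)c(OCc4ccccc4)c3)c1c(O[Si](C)(C)C(C)(C)C)cc(OCC=C)cc1O[Si](C)(C)C(C)(C)C)N1[C@@H](Cc2ccccc2)COC1=O | intermediate
9 | (S)-4-benzyl-3-[(2S,3R)-2-hydroxy-3-ArA-3-Ar345-propanoyl]oxazolidin-2-one | O=C([C@@H](O)[C@H](c3cc(OCc4ccccc4)c(OCc4ccccc4)c(OCc4ccccc4)c3)c1c(O[Si](C)(C)C(C)(C)C)cc(OCC=C)cc1O[Si](C)(C)C(C)(C)C)N1[C@@H](Cc2ccccc2)COC1=O | intermediate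
10 | (2S,3R)-3-ArA-3-Ar345-propane-1,2-diol | OC[C@@H](O)[C@H](c3cc(OCc4ccccc4)c(OCc4ccccc4)c(OCc4ccccc4)c3)c1c(O[Si](C)(C)C(C)(C)C)cc(OCC=C)cc1O[Si](C)(C)C(C)(C)C | intermediate
11 | primary 4-toluenesulfonate of diol 10 | Cc1ccc(cc1)S(=O)(=O)OC[C@@H](O)[C@H](c3cc(OCc4ccccc4)c(OCc4ccccc4)c(OCc4ccccc4)c3)c1c(O[Si](C)(C)C(C)(C)C)cc(OCC=C)cc1O[Si](C)(C)C(C)(C)C | intermediate
12 | (S)-2-[(R)-ArA(Ar345)methyl]oxirane | C1O[C@H]1[C@H](c3cc(OCc4ccccc4)c(OCc4ccccc4)c(OCc4ccccc4)c3)c1c(O[Si](C)(C)C(C)(C)C)cc(OCC=C)cc1O[Si](C)(C)C(C)(C)C | intermediate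
13 | 1,3,5-tris(benzyloxy)benzene | c1c(OCc2ccccc2)cc(OCc2ccccc2)cc1OCc1ccccc1 | starting material
14 | [2,4,6-tris(benzyloxy)phenyl]lithium | [Li]c1c(OCc2ccccc2)cc(OCc2ccccc2)cc1OCc1ccccc1 | intermediate
15 | (1R,2R)-1-ArA-1-Ar345-3-Ar246-propan-2-ol | O[C@H](Cc3c(OCc4ccccc4)cc(OCc4ccccc4)cc3OCc3ccccc3)[C@H](c3cc(OCc4ccccc4)c(OCc4ccccc4)c(OCc4ccccc4)c3)c1c(O[Si](C)(C)C(C)(C)C)cc(OCC=C)cc1O[Si](C)(C)C(C)(C)C | intermediate
16 | (1R,2R)-1-ArA-1-Ar345-3-Ar246-propan-2-yl acetate | CC(=O)O[C@H](Cc3c(OCc4ccccc4)cc(OCc4ccccc4)cc3OCc3ccccc3)[C@H](c3cc(OCc4ccccc4)c(OCc4ccccc4)c(OCc4ccccc4)c3)c1c(O[Si](C)(C)C(C)(C)C)cc(OCC=C)cc1O[Si](C)(C)C(C)(C)C | intermediate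
17 | (1R,2R)-1-[3-allyl-4-hydroxy-2,6-bis(TBS-oxy)phenyl]-1-Ar345-3-Ar246-propan-2-yl acetate | CC(=O)O[C@H](Cc3c(OCc4ccccc4)cc(OCc4ccccc4)cc3OCc3ccccc3)[C@H](c3cc(OCc4ccccc4)c(OCc4ccccc4)c(OCc4ccccc4)c3)c1c(O[Si](C)(C)C(C)(C)C)c(CC=C)c(O)cc1O[Si](C)(C)C(C)(C)C | intermediate
18 | [3,4,5-tris(benzyloxy)phenyl]methanol | OCc1cc(OCc2ccccc2)c(OCc2ccccc2)c(OCc2ccccc2)c1 | starting material
19 | (1R,2R)-1-{3-allyl-2,6-bis(TBS-oxy)-4-[3,4,5-tris(benzyloxy)benzyloxy]phenyl}-1-Ar345-3-Ar246-propan-2-yl acetate | CC(=O)O[C@H](Cc3c(OCc4ccccc4)cc(OCc4ccccc4)cc3OCc3ccccc3)[C@H](c3cc(OCc4ccccc4)c(OCc4ccccc4)c(OCc4ccccc4)c3)c1c(O[Si](C)(C)C(C)(C)C)c(CC=C)c(OCc5cc(OCc6ccccc6)c(OCc6ccccc6)c(OCc6ccccc6)c5)cc1O[Si](C)(C)C(C)(C)C | intermediate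
20 | arylacetaldehyde: 19 with the allyl group cut to CH2CHO | CC(=O)O[C@H](Cc3c(OCc4ccccc4)cc(OCc4ccccc4)cc3OCc3ccccc3)[C@H](c3cc(OCc4ccccc4)c(OCc4ccccc4)c(OCc4ccccc4)c3)c1c(O[Si](C)(C)C(C)(C)C)c(CC=O)c(OCc5cc(OCc6ccccc6)c(OCc6ccccc6)c(OCc6ccccc6)c5)cc1O[Si](C)(C)C(C)(C)C | intermediate
21 | (1R,2R)-1-{3-hydroxy-5,7-bis(TBS-oxy)-2-Ar345-chroman-6-yl}-1-Ar345-3-Ar246-propan-2-yl acetate, mixture of C2/C3 isomers (both centres left open in the SMILES) | CC(=O)O[C@H](Cc3c(OCc4ccccc4)cc(OCc4ccccc4)cc3OCc3ccccc3)[C@H](c3cc(OCc4ccccc4)c(OCc4ccccc4)c(OCc4ccccc4)c3)c1c(O[Si](C)(C)C(C)(C)C)c2c(cc1O[Si](C)(C)C(C)(C)C)OC(c5cc(OCc6ccccc6)c(OCc6ccccc6)c(OCc6ccccc6)c5)C(O)C2 | intermediate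
22 | flavan-3-one: 21 with C3=O, C2 epimers interconverting (C2 left open in the SMILES) | CC(=O)O[C@H](Cc3c(OCc4ccccc4)cc(OCc4ccccc4)cc3OCc3ccccc3)[C@H](c3cc(OCc4ccccc4)c(OCc4ccccc4)c(OCc4ccccc4)c3)c1c(O[Si](C)(C)C(C)(C)C)c2c(cc1O[Si](C)(C)C(C)(C)C)OC(c5cc(OCc6ccccc6)c(OCc6ccccc6)c(OCc6ccccc6)c5)C(=O)C2 | intermediate
23 | (1R,2R)-1-{(2R,3R)-3-hydroxy-5,7-bis(TBS-oxy)-2-Ar345-chroman-6-yl}-1-Ar345-3-Ar246-propan-2-yl acetate | CC(=O)O[C@H](Cc3c(OCc4ccccc4)cc(OCc4ccccc4)cc3OCc3ccccc3)[C@H](c3cc(OCc4ccccc4)c(OCc4ccccc4)c(OCc4ccccc4)c3)c1c(O[Si](C)(C)C(C)(C)C)c2c(cc1O[Si](C)(C)C(C)(C)C)O[C@H](c5cc(OCc6ccccc6)c(OCc6ccccc6)c(OCc6ccccc6)c5)[C@H](O)C2 | intermediate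
24 | (1R,2R)-1-{(2R,3R)-3-hydroxy-5,7-bis(TBS-oxy)-2-Ar345-chroman-6-yl}-1-Ar345-3-Ar246-propan-2-ol | O[C@H](Cc3c(OCc4ccccc4)cc(OCc4ccccc4)cc3OCc3ccccc3)[C@H](c3cc(OCc4ccccc4)c(OCc4ccccc4)c(OCc4ccccc4)c3)c1c(O[Si](C)(C)C(C)(C)C)c2c(cc1O[Si](C)(C)C(C)(C)C)O[C@H](c5cc(OCc6ccccc6)c(OCc6ccccc6)c(OCc6ccccc6)c5)[C@H](O)C2 | intermediate
25 | 3,4,5-tris(benzyloxy)benzoic acid | OC(=O)c1cc(OCc2ccccc2)c(OCc2ccccc2)c(OCc2ccccc2)c1 | starting material
26 | bis[3,4,5-tris(benzyloxy)benzoate] of 24 (esters on C3–O and Cb–O) | O=C(O[C@H](Cc3c(OCc4ccccc4)cc(OCc4ccccc4)cc3OCc3ccccc3)[C@H](c3cc(OCc4ccccc4)c(OCc4ccccc4)c(OCc4ccccc4)c3)c1c(O[Si](C)(C)C(C)(C)C)c2c(cc1O[Si](C)(C)C(C)(C)C)O[C@H](c5cc(OCc6ccccc6)c(OCc6ccccc6)c(OCc6ccccc6)c5)[C@H](OC(=O)c5cc(OCc6ccccc6)c(OCc6ccccc6)c(OCc6ccccc6)c5)C2)c3cc(OCc4ccccc4)c(OCc4ccccc4)c(OCc4ccccc4)c3 | intermediate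
27 | 26 with free 5-OH and 7-OH (pentadeca-O-benzyl target) | O=C(O[C@H](Cc3c(OCc4ccccc4)cc(OCc4ccccc4)cc3OCc3ccccc3)[C@H](c3cc(OCc4ccccc4)c(OCc4ccccc4)c(OCc4ccccc4)c3)c1c(O)c2c(cc1O)O[C@H](c5cc(OCc6ccccc6)c(OCc6ccccc6)c(OCc6ccccc6)c5)[C@H](OC(=O)c5cc(OCc6ccccc6)c(OCc6ccccc6)c(OCc6ccccc6)c5)C2)c3cc(OCc4ccccc4)c(OCc4ccccc4)c(OCc4ccccc4)c3 | intermediate
28 | CNP0240551.1: (2R,3R)-flavan-3-yl gallate carrying at C6 the (1R,2R)-1-(3,4,5-trihydroxyphenyl)-2-galloyloxy-3-(2,4,6-trihydroxyphenyl)propyl group | O=C(O[C@H](Cc1c(O)cc(O)cc1O)[C@H](c1cc(O)c(O)c(O)c1)c1c(O)cc2c(c1O)C[C@@H](OC(=O)c1cc(O)c(O)c(O)c1)[C@@H](c1cc(O)c(O)c(O)c1)O2)c1cc(O)c(O)c(O)c1 | target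

**Summary**

Total step count: 19. Longest linear sequence: 19 steps (1 to 28); 4, 6, 13, 18 and 25 enter as purchased building blocks.

Steps most likely to fail:

1. Step 13 (photocyclisation). The excited arylacetaldehyde may lose CO by α-cleavage, be quenched by charge transfer from ring A, or the biradical may return to starting aldehyde faster than it closes. Fallback with known chemistry, setting out from phenol 17 and coming back at 21:
   - Cross-metathesis of 17 with 5-vinyl-1,2,3-tris(benzyloxy)benzene (second-generation Hoveyda–Grubbs catalyst, CH2Cl2, 40 °C) should give the (E)-1,3-diarylpropene F1.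
   - Dihydroxylation (OsO4 cat., N-methylmorpholine N-oxide, acetone/H2O) should give the syn-diol F2.
   - Orthoester cyclisation (HC(OEt)3, pyridinium 4-toluenesulfonate, 1,2-dichloroethane, rt then 60 °C) lets the free O1 phenol displace the benzylic oxygen with inversion, giving the 2,3-trans-flavan-3-yl formate F3.
   - Ammonolysis (NH3, MeOH, 0 °C) returns the 2,3-trans members of 21, which enter step 14 unchanged.
   - Ring C is then closed at O1–C2 instead of C2–C3; the configurations at C2 and C3 are irrelevant because steps 14 and 15 reset them.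

2. Step 15 (dynamic kinetic transfer hydrogenation). Catalyst control over which C2 epimer is reduced may be weak or of the wrong sense for this ketone, which is not an aryl ketone, or C2 may epimerise too slowly. Fallback, setting out from 22 and coming back at 23:
   - Substrate-controlled reduction with LiBH(s-Bu)3 (THF, −78 °C), which delivers hydride anti to the C2 aryl group in both epimers, should give 23 together with its (2S,3S)-cis diastereomer F4.
   - The two are diastereomers because of the chalcan stereocentres and should separate by chromatography.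
   - F4 is returned to 22 by Dess–Martin oxidation, equilibrated at C2 with Et3N and reduced again.

3. Step 4 (conjugate addition). The β-carbon of 5 is flanked by two ortho silyloxy groups and deactivated by three oxygen donors, so addition may be slow and attack at the imide carbonyls may take over. Fallback, setting out from aldehyde 3 and coming back at diol 10:
   - Still–Gennari olefination of 3 (bis(2,2,2-trifluoroethyl) (methoxycarbonylmethyl)phosphonate, KN(SiMe3)2, 18-crown-6, THF, −78 °C) should give methyl (Z)-3-ArA-acrylate F5.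
   - Reduction with i-Bu2AlH should give the (Z)-allylic alcohol F6.
   - Sharpless epoxidation (Ti(OiPr)4, D-(−)-diethyl tartrate, t-BuOOH, 4 Å sieves, −20 °C) should give the (2R,3S)-cis-epoxy alcohol F7.
   - Opening of F7 at the benzylic carbon with Grignard reagent 7 and CuI (THF, −30 °C), with inversion, should give diol 10.
   - Ca is then set by SN2 arylation of a reagent-controlled epoxide instead of by the auxiliary, and steps 5 and 6 are not needed.

Further compounds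
F1 | step 13 | (1R,2R)-1-{4-hydroxy-2,6-bis(TBS-oxy)-3-[(E)-3-Ar345-allyl]phenyl}-1-Ar345-3-Ar246-propan-2-yl acetate | CC(=O)O[C@H](Cc3c(OCc4ccccc4)cc(OCc4ccccc4)cc3OCc3ccccc3)[C@H](c3cc(OCc4ccccc4)c(OCc4ccccc4)c(OCc4ccccc4)c3)c1c(O[Si](C)(C)C(C)(C)C)c(C/C=C/c5cc(OCc6ccccc6)c(OCc6ccccc6)c(OCc6ccccc6)c5)c(O)cc1O[Si](C)(C)C(C)(C)C
F2 | step 13 | syn-2,3-diol of F1 (both syn isomers; the two new centres left open) | CC(=O)O[C@H](Cc3c(OCc4ccccc4)cc(OCc4ccccc4)cc3OCc3ccccc3)[C@H](c3cc(OCc4ccccc4)c(OCc4ccccc4)c(OCc4ccccc4)c3)c1c(O[Si](C)(C)C(C)(C)C)c(CC(O)C(O)c5cc(OCc6ccccc6)c(OCc6ccccc6)c(OCc6ccccc6)c5)c(O)cc1O[Si](C)(C)C(C)(C)C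
F3 | step 13 | 3-O-formate of the 2,3-trans isomers of 21 (C2 and C3 left open) | CC(=O)O[C@H](Cc3c(OCc4ccccc4)cc(OCc4ccccc4)cc3OCc3ccccc3)[C@H](c3cc(OCc4ccccc4)c(OCc4ccccc4)c(OCc4ccccc4)c3)c1c(O[Si](C)(C)C(C)(C)C)c2c(cc1O[Si](C)(C)C(C)(C)C)OC(c5cc(OCc6ccccc6)c(OCc6ccccc6)c(OCc6ccccc6)c5)C(OC=O)C2
F4 | step 15 | (2S,3S)-cis diastereomer of 23 | CC(=O)O[C@H](Cc3c(OCc4ccccc4)cc(OCc4ccccc4)cc3OCc3ccccc3)[C@H](c3cc(OCc4ccccc4)c(OCc4ccccc4)c(OCc4ccccc4)c3)c1c(O[Si](C)(C)C(C)(C)C)c2c(cc1O[Si](C)(C)C(C)(C)C)O[C@@H](c5cc(OCc6ccccc6)c(OCc6ccccc6)c(OCc6ccccc6)c5)[C@@H](O)C2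
F5 | step 4 | methyl (Z)-3-ArA-acrylate | COC(=O)/C=C\c1c(O[Si](C)(C)C(C)(C)C)cc(OCC=C)cc1O[Si](C)(C)C(C)(C)C
F6 | step 4 | (Z)-3-ArA-prop-2-en-1-ol | OC/C=C\c1c(O[Si](C)(C)C(C)(C)C)cc(OCC=C)cc1O[Si](C)(C)C(C)(C)C
F7 | step 4 | [(2R,3S)-3-ArA-oxiran-2-yl]methanol (cis-epoxide) | OC[C@H]1O[C@H]1c1c(O[Si](C)(C)C(C)(C)C)cc(OCC=C)cc1O[Si](C)(C)C(C)(C)C
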